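128% was the number I began with for birch: my partner ceiling, the coupling partner charged less the protic impurity charged, as a fraction of the substrate charged. Each target costs one substrate and one coupling partner, and each protic impurity destroys one coupling partner.

| setting | birch | maple | elm |
|---|---|---|---|
| substrate | 0.50 mM | 1.5 mM | 5.0 mM |
| coupling partner | 0.650 mM | 0.650 mM | 0.650 mM |
| protic impurity | 0.0100 mM | 0.0100 mM | 0.0100 mM |
| free catalyst | 1.1 µM | 1.1 µM | 1.1 µM |
| time | 3.0 s | 3.0 s | 3.0 s |

    coupling partner + protic impurity → quenched reagent (k1 = 40000 M⁻¹ s⁻¹)
    coupling partner + free catalyst ⇌ catalyst intermediate A (K2 = 4100 M⁻¹, k2 = 4.9 × 10⁷ M⁻¹ s⁻¹)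
    substrate + catalyst intermediate B ⇌ catalyst intermediate C (K3 = 1.3 × 10⁵ M⁻¹, k3 = 3.3 × 10⁶ M⁻¹ s⁻¹)
    catalyst intermediate C → free catalyst + target (k4 = 880 s⁻¹)
    catalyst intermediate A ⇌ catalyst intermediate B (K5 = 4.1, k5 = 4500 s⁻¹)

- amount of target at the end, in percent of the substrate charged for birch, maple, elm, in this order
- how the row runs (hardly changes / falls, then rises / rises, then falls / falls all the way / rises all the way)

- "hardly changes" means that all values lie within two and a half points (for a concentration: within two and a half percent of the largest)
- run time (birch): 3.0 s

I reckoned up the ladder of times, fastest first.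

1. The catalyst turned first. Catalyst intermediate C had a half-life of 0.788 ms, and I summed the waits of one turn in maple to 1.59 ms. The catalyst charge was hardly any of the partner charge, so I made no correction for partner held on it.

2. The protic impurity came next. Its half-life, with the partner near its charge, was 0.0267 s, longer than a turn but far shorter than the run. It cost 1.54% of the partner charge.

3. Then the partner ran down. The ceiling was 42.7% in maple and 12.8% in elm, so there the partner was the limiting reagent. Maple needed 582 turns, which took 0.926 s, less than the run. Elm's substrate wait was shorter. I therefore put target at the ceiling in both.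

4. Birch took the whole run, so I went round again. Its ceiling stood above 100%, which made substrate the limiting reagent, and my first answer, complete conversion, left 21.5% of the partner charge. Putting that back, I found 59.9% of the catalyst as catalyst intermediate B, which gave a pseudo-first-order tail in substrate with half-life 0.319 s. The fixed waits of birch's turns cost 0.618 s, and the remaining 2.38 s left 0.562% of the substrate. My row therefore began at 99.4% and fell.

The forecast gave 99.4%, 42.7% and 12.8%, a row that falls all the way, on these grounds: “Maple and elm: partner is limiting and is exhausted within about 1 s, giving 0.64 mM target.”

The simulation gave 99.5%, 42.7% and 12.8%, a row that falls all the way.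

In maple the coupling partner stood at 0.240% of its charge at 1.50 s, earlier than the end at 3.0 s, and target stood at 42.6% at 1.50 s and at 42.7% at the end, beside a ceiling of 42.7%. In elm the ceiling of 12.8% stood beside 12.8% at the end, a tenfold time changed nothing, and 87.2% of the substrate still stood after 30.0 s.

Its constants are made up; the rest is arithmetic.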